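**Plan**

1. The target 18 is 5-hydroxy-7,8-dimethoxy-2-(2,3,4,5-tetramethoxyphenyl)chromone and has no stereocentre. Ring B has four contiguous oxygens on C2'–C5': C3' and C4' map onto the two methoxy-bearing carbons of dimethyl squarate, C2' and C5' onto its two carbonyl carbons, and C1'/C6' onto a vinyl unit on chromone C2.
2. Retrosynthetic cuts, in order: the two ring-B O–CH3 bonds; the C1'–C2' bond of ring B (back to a 4-alkenyl-4-hydroxycyclobutenone); the C5'–C6' bond (alkenylmagnesium plus squarate); the C1'=C6' alkene (Takai); the pyranone ring (Claisen condensation, cyclodehydration).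
3. Forward: ring A is bought, ring C closes in step 2, the side chain grows CH3 → CHO → CH=CHI → squarate adduct, ring B closes last in step 7, and two O-methylations finish the route.
4. Stereochemistry: only the E alkene (Takai olefination, retained through the magnesium exchange) and one racemic carbinol carbon that is erased on aromatisation.
5. The 5-methoxy group is cleaved before the organomagnesium step, so that the chelated magnesium 5-phenoxide shields the chromone carbonyl; the chelated 5-OH is then left unmethylated at the end.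

Key step: step 7

Assumption: cyclobutenone 14 is made and used as the racemate, since its single stereocentre becomes the sp2 carbon C5' in step 7.

**Step 1**
Reactants: 1 1,2,3,5-tetramethoxybenzene; 2 acetyl chloride
Product: 4 1-(2-hydroxy-3,4,6-trimethoxyphenyl)ethan-1-one, via tetramethoxyacetophenone 3 (not isolated)
Conditions: AlCl3 (2.5 equiv), Et2O, 0 °C to rt; dilute aq. HCl work-up
Reagents that add atoms: none
Why: Friedel–Crafts acylation at one of the two equivalent free positions is followed in the same flask by AlCl3-mediated cleavage of the ortho methoxy group that is flanked on both sides, through a six-membered aluminium chelate with the new ketone.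

**Step 2**
Reactants: 4 1-(2-hydroxy-3,4,6-trimethoxyphenyl)ethan-1-one; 5 ethyl acetate
Product: 7 5,7,8-trimethoxy-2-methyl-4H-chromen-4-one, via aryl butane-1,3-dione 6 (not isolated)
Conditions: NaH (4 equiv), EtOAc (excess), THF, reflux; then conc. HCl, AcOH, 100 °C
Reagents that add atoms: none
Why: Crossed Claisen condensation of the methyl ketone enolate with ethyl acetate gives the 1,3-diketone, and acid-catalysed cyclodehydration of the phenol onto the distal carbonyl closes the 4-pyranone ring, as in the classical 2-methylchromone synthesis.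

**Step 3**
Reactants: 7 5,7,8-trimethoxy-2-methyl-4H-chromen-4-one
Product: 8 5,7,8-trimethoxy-4-oxo-4H-chromene-2-carbaldehyde
Conditions: SeO2 (1.5 equiv), xylene, 140 °C; hot filtration
Reagents that add atoms: selenium dioxide, O=[Se]=O
Why: Riley oxidation of the vinylogously activated 2-methyl group (ene reaction, then 2,3-sigmatropic shift) should stop at the aldehyde, a standard conversion of 2-methylchromones.

**Step 4**
Reactants: 8 5,7,8-trimethoxy-4-oxo-4H-chromene-2-carbaldehyde
Product: 9 2-[(E)-2-iodoethenyl]-5,7,8-trimethoxy-4H-chromen-4-one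
Conditions: CrCl2 (6 equiv), CHI3 (2 equiv), THF, 0 °C to rt
Reagents that add atoms: iodoform, IC(I)I
Why: Takai olefination with the geminal dichromium species from iodoform and divalent chromium is selective for aldehydes over the chromone ketone and should give the E iodoalkene through anti elimination.

**Step 5**
Reactants: 9 2-[(E)-2-iodoethenyl]-5,7,8-trimethoxy-4H-chromen-4-one
Product: 10 5-hydroxy-2-[(E)-2-iodoethenyl]-7,8-dimethoxy-4H-chromen-4-one
Conditions: BCl3 (1.3 equiv, 1 M in CH2Cl2), CH2Cl2, −78 to 0 °C; water
Reagents that add atoms: none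
Why: Only the peri 5-methoxy group can form a six-membered boron chelate with the C4 carbonyl, so chelation-directed ether cleavage should remove that methyl alone and leave the other aryl ethers and the alkenyl iodide untouched.

**Step 6**
Reactants: 10 5-hydroxy-2-[(E)-2-iodoethenyl]-7,8-dimethoxy-4H-chromen-4-one; 11 dimethyl squarate (3,4-dimethoxycyclobut-3-ene-1,2-dione)
Product: 14 racemic 4-hydroxy-4-[(E)-2-(5-hydroxy-7,8-dimethoxy-4-oxo-4H-chromen-2-yl)ethenyl]-2,3-dimethoxycyclobut-2-en-1-one, via magnesium phenoxide 12 (not isolated), via alkenylmagnesium chloride 13 (not isolated)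
Conditions: MeMgCl (1.0 equiv), LiCl (1.0 equiv), THF, −40 °C; iPrMgCl·LiCl (1.1 equiv), −40 to −20 °C; cannulate into 11 (1.5 equiv), THF, −78 °C; aq. NH4Cl
Reagents that add atoms: none
Why: MeMgCl first converts the 5-OH into a chelated magnesium phenoxide that turns C4=O into an unreactive vinylogous carboxylate, iodine–magnesium exchange with iPrMgCl·LiCl then gives the E-alkenyl Grignard reagent with retention of geometry, and its 1,2-addition to one of the two equivalent squarate carbonyls (inverse addition, excess squarate) gives the tertiary carbinol as a racemate whose configuration is irrelevant (halogen–magnesium exchange on a hydroxyl-bearing substrate, then Grignard addition to a squarate ester).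

**Step 7**
Reactants: 14 racemic 4-hydroxy-4-[(E)-2-(5-hydroxy-7,8-dimethoxy-4-oxo-4H-chromen-2-yl)ethenyl]-2,3-dimethoxycyclobut-2-en-1-one
Product: 17 2-(2,5-dihydroxy-3,4-dimethoxyphenyl)-5-hydroxy-7,8-dimethoxy-4H-chromen-4-one, via dienylketene 15 (not isolated), via cyclohexadienone 16 (not isolated)
Conditions: degassed p-xylene (0.01 M), 138 °C, argon
Reagents that add atoms: none
Why: Heating should open the cyclobutenone by conrotatory 4π cleavage of its C1–C4 bond to the (3Z,5E)-dienylketene 15, whose ketene carbon then bonds to the chromone-bearing alkene terminus in a thermal disrotatory 6π electrocyclisation to cyclohexadienone 16, and enolisation of 16 gives hydroquinone 17. The closest known reaction type is the Moore ring expansion of 4-alkenyl-4-hydroxycyclobutenones to hydroquinones. Ring B is the only ring formed, and it closes by this 6π electrocyclisation, which makes the C1'–C2' bond (C2' is the former squarate carbonyl carbon, C1' the former alkene carbon on chromone C2). The sp3 carbon that appears in 16 is lost on aromatisation and the racemic carbinol carbon of 14 becomes C5', so no stereocentre has to be controlled. The step needs torquoselective opening with the hydroxyl turning outward and the alkenyl group inward, which the donor hydroxyl on C4 secures as in other 4-hydroxycyclobutenones, so that ketene and alkene sit cis on the new enol double bond, while the E alkene keeps the chromone on the outside of the closing termini. The chelated 5-OH is too poor a nucleophile to intercept the ketene, and high dilution under argon should suppress intermolecular trapping and oxidation to the quinone.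

**Step 8**
Reactants: 17 2-(2,5-dihydroxy-3,4-dimethoxyphenyl)-5-hydroxy-7,8-dimethoxy-4H-chromen-4-one
Product: 18 5-hydroxy-7,8-dimethoxy-2-(2,3,4,5-tetramethoxyphenyl)-4H-chromen-4-one
Conditions: Me2SO4 (2.3 equiv), K2CO3 (3 equiv), degassed acetone, 56 °C, argon
Reagents that add atoms: dimethyl sulfate, COS(=O)(=O)OC
Why: Williamson O-methylation should take the two ring-B phenols, while the 5-OH, locked in a hydrogen bond to the C4 carbonyl, is much less acidic and nucleophilic and is expected to stay free under these mild conditions, as in the classical partial methylation of 5-hydroxyflavones.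

**Compound list**

1 | 1,2,3,5-tetramethoxybenzene | COc1cc(OC)c(OC)c(OC)c1 | starting material
2 | acetyl chloride | CC(=O)Cl | starting material
3 | 1-(2,3,4,6-tetramethoxyphenyl)ethan-1-one | CC(=O)c1c(OC)cc(OC)c(OC)c1OC | intermediate (not isolated)
4 | 1-(2-hydroxy-3,4,6-trimethoxyphenyl)ethan-1-one | CC(=O)c1c(OC)cc(OC)c(OC)c1O | intermediate
5 | ethyl acetate | CCOC(C)=O | starting material
6 | 1-(2-hydroxy-3,4,6-trimethoxyphenyl)butane-1,3-dione | CC(=O)CC(=O)c1c(OC)cc(OC)c(OC)c1O | intermediate (not isolated)
7 | 5,7,8-trimethoxy-2-methyl-4H-chromen-4-one | Cc1cc(=O)c2c(OC)cc(OC)c(OC)c2o1 | intermediate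
8 | 5,7,8-trimethoxy-4-oxo-4H-chromene-2-carbaldehyde | O=Cc1cc(=O)c2c(OC)cc(OC)c(OC)c2o1 | intermediate
9 | 2-[(E)-2-iodoethenyl]-5,7,8-trimethoxy-4H-chromen-4-one | I/C=C/c1cc(=O)c2c(OC)cc(OC)c(OC)c2o1 | intermediate
10 | 5-hydroxy-2-[(E)-2-iodoethenyl]-7,8-dimethoxy-4H-chromen-4-one | I/C=C/c1cc(=O)c2c(O)cc(OC)c(OC)c2o1 | intermediate
11 | dimethyl squarate (3,4-dimethoxycyclobut-3-ene-1,2-dione) | COC1=C(OC)C(=O)C1=O | starting material
12 | chloromagnesium 2-[(E)-2-iodoethenyl]-7,8-dimethoxy-4-oxo-4H-chromen-5-olate | I/C=C/c1cc(=O)c2c(O[Mg]Cl)cc(OC)c(OC)c2o1 | intermediate (not isolated)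
13 | chloromagnesium 2-[(E)-2-(chloromagnesio)ethenyl]-7,8-dimethoxy-4-oxo-4H-chromen-5-olate | Cl[Mg]/C=C/c1cc(=O)c2c(O[Mg]Cl)cc(OC)c(OC)c2o1 | intermediate (not isolated)
14 | racemic 4-hydroxy-4-[(E)-2-(5-hydroxy-7,8-dimethoxy-4-oxo-4H-chromen-2-yl)ethenyl]-2,3-dimethoxycyclobut-2-en-1-one | COC1=C(OC)C(O)(/C=C/c2cc(=O)c3c(O)cc(OC)c(OC)c3o2)C1=O | intermediate (key-step precursor)
15 | (3Z,5E)-4-hydroxy-6-(5-hydroxy-7,8-dimethoxy-4-oxo-4H-chromen-2-yl)-2,3-dimethoxyhexa-1,3,5-trien-1-one | O=C=C(OC)/C(OC)=C(\C=C\c1cc(=O)c2c(O)cc(OC)c(OC)c2o1)O | intermediate (not isolated)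
16 | racemic 4-hydroxy-6-(5-hydroxy-7,8-dimethoxy-4-oxo-4H-chromen-2-yl)-2,3-dimethoxycyclohexa-2,4-dien-1-one | O=C1C(OC)=C(OC)C(O)=CC1c1cc(=O)c2c(O)cc(OC)c(OC)c2o1 | intermediate (not isolated)
17 | 2-(2,5-dihydroxy-3,4-dimethoxyphenyl)-5-hydroxy-7,8-dimethoxy-4H-chromen-4-one | COc1c(O)cc(-c2cc(=O)c3c(O)cc(OC)c(OC)c3o2)c(O)c1OC | intermediate (key-step product)
18 | 5-hydroxy-7,8-dimethoxy-2-(2,3,4,5-tetramethoxyphenyl)-4H-chromen-4-one | COc1cc(-c2cc(=O)c3c(O)cc(OC)c(OC)c3o2)c(OC)c(OC)c1OC | target

**Step count and risks**

Total step count: 8. Longest linear sequence: 8 steps (1 to 18); compounds 2, 5 and 11 enter as purchased reagents.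

The three steps most likely to fail:

Step 6. The iodine–magnesium exchange on the electron-rich phenoxide may be slow enough that isopropylmagnesium chloride or the alkenyl Grignard reagent adds to the chromone of a second molecule, or the adduct may take up a second alkenyl group. The fallback avoids any carbanion next to the chromone and joins the two halves by olefin cross-metathesis; it sets out from 8 and 11 and returns at 14. Wittig methylenation of 8 (Ph3PCH3Br, KOtBu, THF, 0 °C) should give 2-ethenyl-5,7,8-trimethoxy-4H-chromen-4-one F1. Chelation-directed demethylation with BCl3 (CH2Cl2, −78 to 0 °C) then gives 2-ethenyl-5-hydroxy-7,8-dimethoxy-4H-chromen-4-one F2. Separately, vinylmagnesium bromide is added to 11 (THF, −78 °C) to give 4-ethenyl-4-hydroxy-2,3-dimethoxycyclobut-2-en-1-one F3. Cross-metathesis of F2 with excess F3 using the second-generation Hoveyda–Grubbs catalyst, RuCl2(SIMes)(=CH-C6H4-2-OiPr), in CH2Cl2 at 40 °C, well below the ring-expansion temperature, should give the E alkene 14.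

Step 7. The ring opening may proceed in part with the hydroxyl turning inward, so that the ketene lactonises to a butenolide instead of closing onto the alkene. The dienylketene may also be consumed intermolecularly, or the hydroquinone may oxidise during the reaction. The fallback builds ring B from a pre-oxygenated arene by the chalcone route; it sets out from 4 and returns at 18. Rieche formylation of commercial 1,2,3,4-tetramethoxybenzene (Cl2CHOMe, TiCl4, CH2Cl2, 0 °C) gives 2,3,4,5-tetramethoxybenzaldehyde F4. Claisen–Schmidt condensation of F4 with 4 (KOH, EtOH, rt) gives (E)-1-(2-hydroxy-3,4,6-trimethoxyphenyl)-3-(2,3,4,5-tetramethoxyphenyl)prop-2-en-1-one F5. Iodine-catalysed oxidative cyclisation (I2 cat., DMSO, 130 °C) gives 5,7,8-trimethoxy-2-(2,3,4,5-tetramethoxyphenyl)-4H-chromen-4-one F6. Chelation-directed cleavage of the 5-methoxy group with BCl3 (CH2Cl2, 0 °C) then gives 18.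

Step 3. The Riley oxidation may run on to the carboxylic acid or stall at partial conversion, with colloidal selenium carried into the product. The fallback replaces direct oxidation by enamine formation and oxidative cleavage; it sets out from 7 and returns at 8. Condensation of 7 with N,N-dimethylformamide dimethyl acetal (DMF, 120 °C) should give 2-[(E)-2-(dimethylamino)ethenyl]-5,7,8-trimethoxy-4H-chromen-4-one F7. Cleavage of the enamine double bond with NaIO4 (THF/H2O, rt) then gives aldehyde 8.

**Further compounds**

F1 | step 6 | 2-ethenyl-5,7,8-trimethoxy-4H-chromen-4-one | C=Cc1cc(=O)c2c(OC)cc(OC)c(OC)c2o1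
F2 | step 6 | 2-ethenyl-5-hydroxy-7,8-dimethoxy-4H-chromen-4-one | C=Cc1cc(=O)c2c(O)cc(OC)c(OC)c2o1
F3 | step 6 | 4-ethenyl-4-hydroxy-2,3-dimethoxycyclobut-2-en-1-one | COC1=C(OC)C(O)(C=C)C1=O
F4 | step 7 | 2,3,4,5-tetramethoxybenzaldehyde | COc1cc(C=O)c(OC)c(OC)c1OC
F5 | step 7 | (E)-1-(2-hydroxy-3,4,6-trimethoxyphenyl)-3-(2,3,4,5-tetramethoxyphenyl)prop-2-en-1-one | O=C(/C=C/c1cc(OC)c(OC)c(OC)c1OC)c1c(O)c(OC)c(OC)cc1OC
F6 | step 7 | 5,7,8-trimethoxy-2-(2,3,4,5-tetramethoxyphenyl)-4H-chromen-4-one | COc1cc(-c2cc(=O)c3c(OC)cc(OC)c(OC)c3o2)c(OC)c(OC)c1OC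
F7 | step 3 | 2-[(E)-2-(dimethylamino)ethenyl]-5,7,8-trimethoxy-4H-chromen-4-one | CN(C)/C=C/c1cc(=O)c2c(OC)cc(OC)c(OC)c2o1
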